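Count the reagent.

| setting | Wednesday's | Monday's | Friday's | flask |
|---|---|---|---|---|
| substrate | 28 mM | 44 mM | 20 mM | 20 mM |
| reagent | 22 mM (fed, over 5.0 h) | 22 mM (fed, over 5.0 h) | 22 mM (fed, over 5.0 h) | 22.0 mM (fed, over 5.0 h) |
| initiator | 2 mM | 2 mM | 1 mM | 2.0 mM |
| remark | run made earlier | run made earlier | run made earlier |  |
| time |  |  |  | 15 d |

| run | time / d | target / % | substrate / % |
|---|---|---|---|
| Wednesday's | 1.25 | 73 | 25 |
| Wednesday's | 2.50 | 78 | 18 |
| Wednesday's | 4.00 | 79 | 14 |
| Wednesday's | 5.00 | 77 | 19 |
| Wednesday's | 6.00 | 81 | 13 |
| Wednesday's | 8.00 | 77 | 14 |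
| Wednesday's | 10.0 | 77 | 13 |
| Monday's | 0.500 | 31 | 68 |
| Monday's | 1.25 | 49 | 45 |
| Monday's | 2.50 | 48 | 47 |
| Monday's | 4.00 | 52 | 48 |
| Monday's | 5.00 | 47 | 49 |
| Monday's | 8.00 | 52 | 46 |
| Monday's | 10.0 | 52 | 43 |
| Friday's | 0.625 | 70 | 30 |
| Friday's | 1.25 | 96 | 0 |
| Friday's | 2.50 | 100 | 0 |
| Friday's | 5.00 | 100 | 3 |
| Friday's | 10.0 | 99 | 0 |

(each reading ± 2 percentage points)

- at 15 d, what has stopped the reaction, if anything has (all of the substrate has reacted / the reagent has run out first / forward and back rates have come level / it is still moving)
- how much target there is at 15 d, in percent of the substrate charged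

- the reaction counts as stopped when no species that holds the substrate changes by six tenths of a point or more over the second half of the time

At the last reading, Monday's target reads 22.9 mM and Wednesday's 21.6 mM, both close to the 22 mM of reagent charged, which reads as one reagent per target. For this flask, c(reagent)/c(substrate) is 110 %. We call this ratio the reagent ceiling: the most target the reagent can make, in percent of the substrate charged. It stands above 100 %, so our upper bound is the substrate charge, 100 %.

For a lower bound, we take the shortfall of target plus substrate at Wednesday's last reading, 2.80 mM, larger than Monday's 2.20 mM. Lost from this flask, it leaves 86.0 %. Friday's run is closer: the same substrate and reagent, with half the initiator, reading 100 % target at 2.50 d and a shortfall of 1 percentage point at its last reading. Scaled up with the initiator, that shortfall gives 98.0 %, which we hold as an estimate and not as a bound, for a reading scatters by 2 points.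

The forecast, holding that the flask “should finish at least as fast” as Friday's, gives 100 % of target and says all of the substrate has reacted. That is the top of our bracket.

The flask gives 98.0 % of target at 15 d: all of the substrate has reacted.

    initiator → 2 initiating radical (k = 1.30 × 10⁻⁶ s⁻¹)
    reagent + first chain carrier → target + second chain carrier (k = 4000 M⁻¹ s⁻¹)
    2 first chain carrier → ended chains (k = 4.00 × 10⁷ M⁻¹ s⁻¹)
    substrate + initiating radical → capped initiator + first chain carrier (k = 4.90 × 10⁵ M⁻¹ s⁻¹)
    substrate + second chain carrier → by-product + first chain carrier (k = 14000 M⁻¹ s⁻¹)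

In this flask substrate stands at 0 % of its charge and reagent at 11 %, making substrate the limiting reagent. The ceiling reckons that reagent remainder as 10.9 %. A neighbour flask, charged like this one but with 34 mM of substrate, has a ceiling of 64.7 %, and it ends with 0 % of its reagent and 64.7 % of target.

(The numbers in the tables are simulated with made-up constants; the scatter is artificial.)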